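**Retrosynthetic overview**
- The target is a trans-fused cyclobutane/cyclononane carrying a trans-fused pyran and a dearomatised acylphloroglucinol. Enabling feature: the two cyclobutane CH carbons are linked 1,4 through CMe2–CH2; one is allylic to the exocyclic C=CH2 (γ-carbon of an allylsilane if the =CH2 carbon carries SiMe3), the other lies two carbons from the ring CH2 next to the ether carbon (β-carbon of an E-enone if that CH2 is a C=O).
- Key disconnection: the bond between the two cyclobutane CH carbons, opened to an eleven-membered enone–allylsilane. Closing it copies the humulyl → caryophyllenyl cation step of the biosynthesis, with Me3Si in place of the proton lost from the methyl group and the ketone as a removable activator.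
- Pyran: hetero-Diels–Alder reaction of the o-quinone methide from norflavesone with the 2,3-alkene of a zerumbone-derived dienol. The 6,7-alkene is masked as an (R,R)-epoxide (Shi epoxidation), which carries the absolute configuration and later becomes the allylsilane.
- Ring order: cyclohexadienone (dearomatising methylation) and eleven-membered carbocycle (bought as zerumbone) → pyran (step 5) → cyclobutane (step 9; the same bond turns the eleven- into the nine-membered ring). The activating ketone is then removed (steps 10–12).

Key step: step 9

Assumption: 7, 9 and 14 are carried as mixtures of epimers at the carbinol carbon (left undefined in their SMILES), because this centre becomes a ketone (step 6) or a CH2 group (step 12).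

Step 1
Reactants: 1 phloroglucinol; 2 isobutyryl chloride
Product: 3 2-methyl-1-(2,4,6-trihydroxyphenyl)propan-1-one
Conditions: AlCl3 (3 equiv), PhNO2, 60 °C; then aq. HCl
Reagents that add atoms: none
Why: Friedel–Crafts acylation of the symmetric, electron-rich triol, in which the first acyl group deactivates the ring against a second acylation.

Step 2
Reactants: 3 2-methyl-1-(2,4,6-trihydroxyphenyl)propan-1-one
Product: 4 norflavesone
Conditions: NaOMe (3.3 equiv), MeI (3 equiv), MeOH, 0 °C → rt; then aq. HCl
Reagents that add atoms: iodomethane CI
Why: Dearomatising C-methylation of the acylphloroglucinol polyanion, in which two methyl groups enter geminally at one ring carbon and one at the other free carbon; three equivalents should give mainly the trimethyl compound, to be separated from under- and over-methylated material.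

Step 3
Reactants: 5 zerumbone
Product: 6 (6R,7R)-zerumbone 6,7-epoxide
Conditions: 1,2:4,5-di-O-isopropylidene-β-D-erythro-2,3-hexodiulo-2,6-pyranose (30 mol%), KHSO5 (as 2KHSO5·KHSO4·K2SO4), K2CO3, Bu4NHSO4, MeCN–CH2(OMe)2–aq. Na2B4O7 buffer, 0 °C
Reagents that add atoms: potassium peroxymonosulfate [K+].[O-]S(=O)(=O)OO
Why: Shi asymmetric epoxidation, in which the chiral dioxirane attacks only the isolated, electron-rich trisubstituted E-alkene (both enone double bonds are deactivated) through the spiro transition state, which should set both epoxide carbons as R.

Step 4
Reactants: 6 (6R,7R)-zerumbone 6,7-epoxide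
Product: 7 (6R,7R)-6,7-epoxyzerumbol (both carbinol epimers)
Conditions: NaBH4, CeCl3·7H2O, MeOH, 0 °C
Reagents that add atoms: none
Why: Luche 1,2-reduction of the cross-conjugated dienone, needed because an enone alkene does not add to an electron-poor quinone methide; the new carbinol centre is not controlled and is erased in step 6.

Step 5
Reactants: 7 (6R,7R)-6,7-epoxyzerumbol; 4 norflavesone
Product: 9 pyran-fused epoxy alcohol, via o-quinone methide 8 (not isolated)
Conditions: TEMPO (2,2,6,6-tetramethylpiperidin-1-oxyl, 0.3 equiv), Ag2O (2 equiv), slow addition of 4, THF, 25 → 40 °C
Reagents that add atoms: none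
Why: TEMPO/Ag2O dehydrogenation of the ring methyl of 4 gives o-quinone methide 8, which adds in an inverse-electron-demand hetero-Diels–Alder reaction to the only trisubstituted alkene of 7 (the other is masked as the epoxide) with oxygen going to the methyl-bearing carbon; suprafacial addition to the E-alkene fixes the trans ring fusion, and the face of attack relative to the enantiopure epoxide decides the absolute configuration of the two new centres (the series shown is carried on; its face diastereomer is removed after step 6).

Step 6
Reactants: 9 pyran-fused epoxy alcohol
Product: 10 pyran-fused epoxy enone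
Conditions: MnO2 (activated, excess), CH2Cl2, 25 °C; chromatography
Reagents that add atoms: none
Why: MnO2 oxidation of the allylic alcohol merges both carbinol epimers into one E-enone and leaves epoxide and enol untouched, after which the two pyran-face diastereomers, now differing only in the relation of pyran to epoxide, are separated by chromatography.

Step 7
Reactants: 10 pyran-fused epoxy enone
Product: 11 methylidene allylic alcohol
Conditions: Et2AlCl + lithium 2,2,6,6-tetramethylpiperidide (4 equiv of the aluminium amide), toluene, 0 °C; aq. potassium sodium tartrate
Reagents that add atoms: none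
Why: Base-mediated epoxide-to-allylic-alcohol isomerisation with a bulky aluminium amide (syn β-elimination), in which the proton is taken from the methyl group and the C–O bond at the tertiary carbon breaks, so that the exocyclic methylene forms and the carbinol carbon keeps its R configuration; the ketone cannot enolise (quaternary carbon on one side, vinylic CH on the other) and the first equivalent of reagent only deprotonates the acidic enol.

Step 8
Reactants: 11 methylidene allylic alcohol
Product: 12 allylsilane enone
Conditions: Pd(BF4)2(MeCN)4 (5 mol%), Me3SiSiMe3 (2 equiv), DMSO–MeOH, 50 °C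
Reagents that add atoms: hexamethyldisilane C[Si](C)(C)[Si](C)(C)C
Why: Palladium-catalysed allylic silylation of a free allylic alcohol with a disilane, in which ionisation gives a π-allyl complex of divalent palladium and the silyl group is delivered to the unhindered CH2 terminus, moving the double bond into the ring (ring CH2 groups trans, as in zerumbone) and removing the carbinol centre.

Step 9
Reactants: 12 allylsilane enone
Product: 13 keto-target (trans-fused cyclobutane formed)
Conditions: EtAlCl2 (3 equiv), CH2Cl2 (0.002 M), −78 → −20 °C; aq. potassium sodium tartrate
Reagents that add atoms: none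
Why: Proposed new method: EtAlCl2 (the first equivalent turns the acidic enol into an aluminium enolate with loss of ethane, so no HCl is set free) chelates the ketone and the neighbouring pyran oxygen and makes the enone β-carbon a stand-in for the humulyl cation, which is attacked across the ring by the γ-carbon of the allylsilane; loss of the silyl group from the β-silyl cation (in place of the methyl proton lost in the biosynthesis of caryophyllene) leaves the exocyclic methylene and an aluminium enolate that is protonated on work-up. The closest known reaction type is the Lewis-acid-promoted intramolecular Hosomi–Sakurai conjugate allylation of enones, known for five- to eight-membered rings but not for a transannular four-membered closure. The cyclobutane closes in a 4-exo-trig mode at the enone and the same bond turns the eleven-membered ring into the nine-membered ring, so no other ring is closed; the strain of the four-membered ring is paid for by the Si–Cl and Al–O bonds that form. Both new stereocentres (the two ring-fusion CH) are set in the transannular transition state: the E-enone and the ring-E allylsilane can overlap only through their inner faces in a crossed arrangement, which should give the trans fusion, and the sense of this arrangement is fixed by the trans-fused pyran (axial methyl, chelated carbonyl) and is expected to lead to the relative configuration of natural caryophyllene oxide, which is that of the target. The step needs 1,4- and not 1,2-addition, trans and not cis fusion, and cyclisation faster than protodesilylation: 1,2-attack would place the E double bond in a six-membered ring and is impossible, the E geometry of both π-units secures trans, and the HCl-free aluminium reagent at low temperature and high dilution suppresses protodesilylation and intermolecular reaction.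

Step 10
Reactants: 13 keto-target
Product: 14 hydroxy-target (either carbinol epimer)
Conditions: NaBH4 (excess), MeOH–THF, 0 °C; then aq. NH4Cl
Reagents that add atoms: none
Why: NaBH4 reduction of the hindered ketone while the β-triketone is protected as its sodium enolate and the exocyclic alkene is inert; the configuration of the new carbinol is irrelevant.

Step 11
Reactants: 14 hydroxy-target
Product: 15 O-(imidazol-1-ylthiocarbonyl) derivative
Conditions: 1,1'-thiocarbonyldiimidazole (3 equiv), 4-(dimethylamino)pyridine (cat.), ClCH2CH2Cl, 70 °C
Reagents that add atoms: 1,1'-thiocarbonyldiimidazole S=C(n1ccnc1)n1ccnc1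
Why: Thioacylation of the secondary alcohol (first half of a Barton–McCombie deoxygenation), any thioacylated enol oxygen being set free again on aqueous work-up.

Step 12
Reactants: 15 O-(imidazol-1-ylthiocarbonyl) derivative
Product: 16 target
Conditions: Bu3SnH (5 equiv, 0.5 M), AIBN (cat.), toluene, 100 °C
Reagents that add atoms: none
Why: Barton–McCombie radical deoxygenation, with the stannane kept concentrated so that hydrogen transfer to the secondary radical outruns transannular addition to the exocyclic methylene; no stereocentre is touched.

**Compound list**
1 | phloroglucinol (benzene-1,3,5-triol) | Oc1cc(O)cc(O)c1 | starting material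
2 | isobutyryl chloride (2-methylpropanoyl chloride) | CC(C)C(Cl)=O | starting material
3 | 2-methyl-1-(2,4,6-trihydroxyphenyl)propan-1-one | CC(C)C(=O)c1c(O)cc(O)cc1O | intermediate
4 | norflavesone, 3,5-dihydroxy-4,6,6-trimethyl-2-(2-methylpropanoyl)cyclohexa-2,4-dien-1-one (one enol tautomer) | CC(C)C(=O)C1=C(O)C(C)=C(O)C(C)(C)C1=O | intermediate
5 | zerumbone, (2E,6E,10E)-2,6,9,9-tetramethylcycloundeca-2,6,10-trien-1-one | C/C1=C\CC/C(C)=C/CC(C)(C)/C=C/C1=O | starting material
6 | (2E,6R,7R,10E)-6,7-epoxy-2,6,9,9-tetramethylcycloundeca-2,10-dien-1-one | C/C1=C\CC[C@@]2(C)O[C@@H]2CC(C)(C)/C=C/C1=O | intermediate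
7 | (2E,6R,7R,10E)-6,7-epoxy-2,6,9,9-tetramethylcycloundeca-2,10-dien-1-ol, both C1 epimers | C/C1=C\CC[C@@]2(C)O[C@@H]2CC(C)(C)/C=C/C1O | intermediate
8 | o-quinone methide, 5-hydroxy-2,2-dimethyl-6-methylidene-4-(2-methylpropanoyl)cyclohex-4-ene-1,3-dione | C=C1C(=O)C(C)(C)C(=O)C(C(=O)C(C)C)=C1O | intermediate (not isolated)
9 | adduct of 8 with the 2,3-double bond of 7 (zerumbone numbering): pyran O on C2, pyran CH2 on C3, trans ring fusion with both centres as in the target, (6R,7R)-epoxide, 10E-alkene, 1-OH (both epimers) | C1C[C@H]2CC3=C(O[C@]2(C)C(O)/C=C/C(C)(C)C[C@H]4O[C@]14C)C(C)(C)C(=O)C(C(=O)C(C)C)=C3O | intermediate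
10 | 1-ketone of 9 (E-enone), single pyran diastereomer, (6R,7R)-epoxide | C1C[C@H]2CC3=C(O[C@]2(C)C(=O)/C=C/C(C)(C)C[C@H]4O[C@]14C)C(C)(C)C(=O)C(C(=O)C(C)C)=C3O | intermediate
11 | allylic alcohol from 10: 6-methylidene, (7R)-hydroxy, E-enone kept | C=C1CC[C@H]2CC3=C(O[C@]2(C)C(=O)/C=C/C(C)(C)C[C@H]1O)C(C)(C)C(=O)C(C(=O)C(C)C)=C3O | intermediate
12 | allylsilane from 11: 6-(trimethylsilylmethyl)-6,7-ene with the two ring CH2 groups trans across the double bond, E-enone | C1C[C@H]2CC3=C(O[C@]2(C)C(=O)/C=C/C(C)(C)C/C=C1\C[Si](C)(C)C)C(C)(C)C(=O)C(C(=O)C(C)C)=C3O | intermediate
13 | keto-target: the target with C=O in place of the ring CH2 next to the ether-bearing quaternary carbon; trans-fused cyclobutane, all four stereocentres as in the target | C=C1CC[C@H]2CC3=C(O[C@]2(C)C(=O)C[C@@H]2[C@@H]1CC2(C)C)C(C)(C)C(=O)C(C(=O)C(C)C)=C3O | intermediate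
14 | secondary alcohol from 13 (either epimer) | C=C1CC[C@H]2CC3=C(O[C@]2(C)C(O)C[C@@H]2[C@@H]1CC2(C)C)C(C)(C)C(=O)C(C(=O)C(C)C)=C3O | intermediate
15 | O-(1H-imidazol-1-ylthiocarbonyl) derivative of 14 | C=C1CC[C@H]2CC3=C(O[C@]2(C)C(OC(=S)n4ccnc4)C[C@@H]2[C@@H]1CC2(C)C)C(C)(C)C(=O)C(C(=O)C(C)C)=C3O | intermediate
16 | CNP0497637.2 | C=C1CC[C@H]2CC3=C(O[C@]2(C)CC[C@@H]2[C@@H]1CC2(C)C)C(C)(C)C(=O)C(C(=O)C(C)C)=C3O | target

**Step count and risks**

Total step count: 12. Longest linear sequence: 10 steps (5 → 16, steps 3–12); steps 1–2 make the quinone methide precursor 4.

Steps most likely to fail: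

1. Step 9 (proposed new method). The silyl group may be lost by protonation before the C–C bond forms. The β-silyl cyclobutylcarbinyl cation may ring-expand before silicon leaves. The ring may close through the other crossed conformer (wrong facial relation to the pyran) or through a parallel arrangement (cis fusion). The fallback uses known reaction types, sets out from 10 and returns at 13. The epoxide of 10 is opened at its secondary carbon with Li2NiBr4 in THF (inversion) to give the bromohydrin F1. Bu3SnH/AIBN (slow addition, benzene, 80 °C) then generates the secondary radical, which adds across the ring to the enone β-carbon; this 4-exo-trig radical conjugate cyclisation has precedent for tethers carrying a quaternary carbon, as here, and gives the tertiary alcohol F2. Dehydration towards the methyl group (SOCl2, pyridine, −20 °C) gives 13, which rejoins the route at step 10.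

2. Step 5. The quinone methide may be consumed by self-condensation or by reversible ether formation with the alcohol faster than it adds to the hindered, inductively deactivated alkene. Attack on the unwanted face would divert material; if that face dominates, the enantiomeric ketone catalyst in step 3 makes the wanted series the major one. The fallback sets out from 3 and 7 and returns at 9. Compound 3 is C-methylated only twice (2 equiv MeI, NaOMe) to the triketone F3. Knoevenagel condensation of F3 with paraformaldehyde (NaOAc, AcOH, toluene, 80 °C) in the presence of 7 generates the same quinone methide 8 slowly and without oxidant, so the cycloaddition can be run hot and with excess triketone.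

3. Step 12. The secondary radical next to the ether carbon may add across the nine-membered ring to the exocyclic methylene, or eject the stabilised enol radical by β-scission, before hydrogen transfer. The fallback avoids radicals, sets out from 13 and returns at 16. KN(SiMe3)2 (2.2 equiv) and PhNTf2 give the enol triflate F4 (only one direction of enolisation exists). Pd(OAc)2/PPh3 with HCO2H and Bu3N in DMF reduces it to the cis-alkene F5. Diimide (potassium azodicarboxylate, AcOH) should then reduce the strained ring alkene in preference to the 1,1-disubstituted methylene and give 16; over-reduction of the methylene is the risk of this last operation.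

Further compounds
F1 | step 9 | bromohydrin from 10: Br on the former epoxide CH (inverted), tertiary OH retained, E-enone | C1C[C@H]2CC3=C(O[C@]2(C)C(=O)/C=C/C(C)(C)C[C@H](Br)[C@]1(C)O)C(C)(C)C(=O)C(C(=O)C(C)C)=C3O
F2 | step 9 | tertiary alcohol: 13 with C(CH3)(OH) in place of C=CH2 | C[C@@]1(O)CC[C@H]2CC3=C(O[C@]2(C)C(=O)C[C@@H]2[C@@H]1CC2(C)C)C(C)(C)C(=O)C(C(=O)C(C)C)=C3O
F3 | step 5 | 3,5-dihydroxy-6,6-dimethyl-2-(2-methylpropanoyl)cyclohexa-2,4-dien-1-one | CC(C)C(=O)C1=C(O)C=C(O)C(C)(C)C1=O
F4 | step 12 | enol trifluoromethanesulfonate of 13 (ring-cis enol double bond) | C=C1CC[C@H]2CC3=C(O[C@]2(C)/C(OS(=O)(=O)C(F)(F)F)=C\[C@@H]2[C@@H]1CC2(C)C)C(C)(C)C(=O)C(C(=O)C(C)C)=C3O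
F5 | step 12 | cis-alkene: 13 with CH=CH in place of C(=O)–CH2 | C=C1CC[C@H]2CC3=C(O[C@]2(C)/C=C\[C@@H]2[C@@H]1CC2(C)C)C(C)(C)C(=O)C(C(=O)C(C)C)=C3O
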